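The easy step is to count what stays behind and not what is made. If starting material and coupling partner react one to one and the coupling partner, being the smaller charge, is consumed, the fraction of starting material left is one minus the partner charge over the starting material charge. Reckoned for north-east, this leftover fraction is 20.0%.

in all of them: free catalyst 1.2 mM

| charge | starting material | coupling partner | remark | time |
|---|---|---|---|---|
| oak | 0.036 M | 0.040 M | run made earlier |  |
| cedar | 0.21 M | 0.040 M | run made earlier |  |
| alder | 0.68 M | 0.040 M | run made earlier |  |
| north-east | 0.050 M | 0.0400 M |  | 8.0 d |
| south | 0.10 M | 0.0400 M |  | 8.0 d |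
| south-east | 0.20 M | 0.0400 M |  | 8.0 d |
| south-west | 0.40 M | 0.0400 M |  | 8.0 d |
| east | 0.80 M | 0.0400 M |  | 8.0 d |

| run | time / d | target / % |
|---|---|---|
| oak | 1.67 | 78 |
| oak | 3.00 | 99 |
| oak | 5.00 | 99 |
| oak | 6.00 | 102 |
| oak | 8.00 | 101 |
| cedar | 0.625 | 8 |
| cedar | 1.25 | 12 |
| cedar | 2.50 | 14 |
| cedar | 4.00 | 21 |
| cedar | 8.00 | 19 |
| alder | 0.625 | 2 |
| alder | 1.25 | 0 |
| alder | 2.50 | 4 |
| alder | 4.00 | 8 |
| alder | 8.00 | 8 |

(scatter of a reading: 2 percentage points)

- "hardly changes" means that all values lie within two and a half points (for a concentration: within two and a half percent of the largest)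

- [target] at the end for north-east, south, south-east, south-west, east, in this order
- how the row runs (rises all the way / hardly changes / rises, then falls / falls, then rises / falls all the way)

Cedar shows the run in slow motion, read with one target formed per partner used. At the first reading, at 0.625 d, its 8% of target means [target] = 0.0168 M, so by that reading 58.0% of the partner and 92.0% of the starting material are left. In the middle, at 2.50 d, the cedar reading leaves 0.0106 M of partner against 0.181 M of starting material, so the small remainder of partner is what is about to matter. At the end, at 8.00 d, the cedar reading leaves 81.0% of the starting material, and the charges give a leftover fraction of 81.0%. Alder reads 92.0% left against 94.1% from its charges, with a scatter of 2 percentage points. Cedar and alder both read level within that scatter from 4.00 d, which is earlier than the asked 8.0 d.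

My own reckoning follows. The coupling partner at 0.0400 M is charged below the lowest starting material charge, 0.050 M, so it is the limiting reagent along the row. The leftover fraction climbs from 20.0% at north-east to 95.0% at east, while [target] reckons to 0.0400 M at north-east and 0.0400 M at east. The forecast agrees, with 0.04 M, 0.04 M, 0.04 M, 0.04 M, 0.04 M, and a row that hardly changes; its ground is “the coupling partner limits these runs”.

The simulation gives 0.0400 M, 0.0400 M, 0.0400 M, 0.0400 M, 0.0400 M, and the row hardly changes.

    coupling partner + free catalyst ⇌ catalyst intermediate A (K = 49.0 M⁻¹, k = 0.0480 M⁻¹ s⁻¹)
    catalyst intermediate A → released group + catalyst intermediate B (k = 4.10 × 10⁻⁴ s⁻¹)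
    starting material + catalyst intermediate B → catalyst intermediate C (k = 0.120 M⁻¹ s⁻¹)
    catalyst intermediate C → free catalyst + target (k = 0.00900 s⁻¹)

North-east ends with 20.0% of its starting material against the 20.0% reckoned, and east with 95.0% against 95.0%. The largest single effect on east is the running short of coupling partner, of which 0% is left at 8.00 d. East stands at 0.0400 M, and the same flask with that shortage taken away reaches 0.192 M, a factor of 4.79.

Readings and results are simulated with made-up constants, noise included.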